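Early in Tuesday's run, at 25.0 min, target stands at 42.1 %, and at each later reading it is lower.

| flask | starting material | reagent | second substrate | third substrate | temperature | remark | time |
|---|---|---|---|---|---|---|---|
| Tuesday's | 0.10 M | 0.30 M | 0.10 M | 0.20 M | 0 °C | run made earlier |  |
| Thursday's | 0.10 M | 0.30 M | 0.40 M | 0.20 M | 35 °C | run made earlier |  |
| zeta | 0.10 M | 0.300 M | 0.200 M | 0.200 M | 35 °C |  | 50 min |
| theta | 0.10 M | 0.300 M | 0.200 M | 0.200 M | 65 °C |  | 50 min |
| epsilon | 0.10 M | 0.300 M | 0.200 M | 0.200 M | 5 °C |  | 50 min |

| run | time / min | target / % | starting material / % |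
|---|---|---|---|
| Tuesday's | 25.0 | 42.1 | 38.6 |
| Tuesday's | 50.0 | 36.4 | 23.8 |
| Tuesday's | 80.0 | 26.9 | 16.8 |
| Tuesday's | 150 | 12.5 | 11.5 |
| Tuesday's | 300 | 1.5 | 8.8 |
| Thursday's | 10.0 | 0 | 47.3 |
| Thursday's | 20.0 | 0.2 | 48.5 |
| Thursday's | 30.0 | 0.9 | 48.7 |
| Thursday's | 40.0 | 0.1 | 48.1 |
| Thursday's | 50.0 | 0 | 47.7 |

(readings scatter by 0.5 percentage points)
1. the best flask by amount of target, in percent of the starting material charged; "all alike" if 1.5 percentage points covers them all (zeta / theta / epsilon / all alike)
2. amount of target at the end, in percent of the starting material charged, zeta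
3. amount of target at the end, in percent of the starting material charged, theta
4. amount of target at the end, in percent of the starting material charged, epsilon
- percentages count the starting material that a species holds: one side product counts as two
- candidate steps: starting material + reagent -> target; second substrate + reagent -> second product; third substrate + reagent -> third product; starting material + target -> side product; target -> over-reaction product

Tuesday's last two readings give a decay constant of 0.0141 min⁻¹, so the half-life of target read from them at 0 °C, the time in which it halves once little new target comes in, is about 49.0 min. Thursday's run has lost 52.7 % of its starting material by 10.0 min, yet its highest target reading is 0.9 %. If that much target was made, and if that highest reading, taken at 30.0 min, is used as a rough figure for what stood at 10.0 min, about 5.87 half-lives passed, which puts the half-life at 35 °C near 1.70 min. Zeta's 50 min is then 29.4 half-lives, so zeta should hold no readable target, and theta, hotter than zeta, is expected to hold none either.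

Taking the logarithm of the half-life as falling evenly with temperature between the two runs, the clock at 5 °C is reckoned to run 1.62 times faster than at 0 °C, which puts the half-life in epsilon at 30.3 min. Read as a stretched Tuesday, epsilon's 50 min stands for 81.0 min, and Tuesday's reading at 80.0 min is 26.9 %.

That stretch is the weak link. Tuesday had c(second substrate) = 0.10 M and epsilon has twice that. Thursday, with 0.40 M and at another temperature, has starting material at 47.7 % in its last reading, against 8.8 % in Tuesday's last reading. Interpolating straight between the two, temperature set aside, epsilon is reckoned to turn over 85.8 % of Tuesday's amount. Scaling Tuesday's reading at 25.0 min by that share, and leaving the faster clock out of this one step, gives an estimate of 36.1 % for target in epsilon at that time. From there 0.824 half-lives follow, which gives an estimate of 20.4 % for epsilon at 50 min.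

The forecast named epsilon and gave 0 % for zeta, 0 % for theta and 25 % for epsilon, within 17 % to 33 %, higher than this reckoning, saying “Tuesday's 36% at 50 min then drops to about 25%”.

The simulation gives epsilon as the best flask, with 0 % in zeta, 0 % in theta and 16.5 % in epsilon.

    starting material + reagent → target (k = 0.00540 M⁻¹ s⁻¹, Ea = 51.0 kJ mol⁻¹)
    second substrate + reagent → second product (k = 0.00800 M⁻¹ s⁻¹, Ea = 44.0 kJ mol⁻¹)
    third substrate + reagent → third product (k = 0.00310 M⁻¹ s⁻¹, Ea = 51.0 kJ mol⁻¹)
    starting material + target → side product (k = 0.00330 M⁻¹ s⁻¹, Ea = 65.0 kJ mol⁻¹)
    target → over-reaction product (k = 4.00 × 10⁻⁴ s⁻¹, Ea = 87.0 kJ mol⁻¹)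
    (constants at 5 °C)

In epsilon, target goes from 29.4 % at 25.0 min to 16.5 % at 50.0 min, while reagent, the limiting reagent, falls from 10.4 % to 2.40 % of its charge. That net fall of target in epsilon corresponds to a half-life of 30.0 min against the 30.3 min reckoned, but the height at 25.0 min stands lower than the 36.1 % reckoned. At 10 °C with zeta's charge, the half-life from 49.0 min comes to 18.8 min. If that flask is taken to reach epsilon's height of 29.4 % 1.62 times sooner than epsilon, the reckoning gives 8.22 % at 50 min, and the simulated flask holds 5.57 %.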